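## The problem

The target is a drimane: a trans-fused decalin whose ring A carries only the C4 gem-dimethyl group, while ring B carries five contiguous stereocentres (C5, C6, C8, C9, C10). The quaternary C10 is the only centre that cannot be corrected later, so it must be set absolutely; the others can be derived from it. C5 and C9 can be set by equilibration (trans ring fusion, equatorial C11 carboxyl), C6 by hydride delivery to the open α face, and C8 by hydrogenation from the α face. The C8 carboxyl is axial and cis to the C9 carboxyl, which is the less stable arrangement, so C8 must be set kinetically and never exposed to strong base afterwards. The 6β oxygen and the 8β carboxyl are 1,3-diaxial, so a free 6-hydroxyl next to an sp3 C8 ester would close a bridged lactone; O6 must therefore be acylated before C8 becomes tetrahedral. The all-E trienoate does not tolerate hydrogenation, strong nucleophiles or ester hydrolysis, so it must be built late and the two carboxyls released without base. The enabling feature is that O6 and the C9 carboxyl sit 1,4 across ring B on either side of the C5–C10 bond. C6 and C9 can therefore begin as the donor and acceptor carbons of one push–pull alkene held in a four-membered ring by C7–C8, and C5=C10 as the alkene of a cyclohexenone.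

## Retrosynthesis

**Carboxyl release and triene (24 ⇒ 23 ⇒ 21 + 22).** The two O–tert-butyl bonds and the C2′=C3′ bond of the side chain are cut. tert-Butyl esters are chosen because acid removes them by alkyl–oxygen cleavage, which touches neither the secondary trienoate nor the epimerisable C8 and C9. Cutting the triene at C2′=C3′ rather than at the C6–O acyl bond leaves phosphonoacetate 21, which survives hydrogenation, and commercial dienal 22. The forward Horner–Wadsworth–Emmons reaction must be E-selective and mild enough not to epimerise C8.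

**C8 and the 6-O-acyl bond (21 ⇒ 20 ⇒ 18 + 19).** The C7–H and C8–H bonds (and the two C–H bonds of ring A) are cut to give diene 20, then the C6–O acyl bond to give allylic alcohol 18 and acid 19. Hydrogenation after acylation is preferred to the reverse order because O6 is then already blocked when the axial C12 ester appears. The precursor has one stereocentre fewer, and the forward reaction only has to add hydrogen to the face opposite the C10 methyl and the 6β ester.

**C6 hydride and the 7-ene (18 ⇒ 17 ⇒ 16 ⇒ 15).** The C6–H bond is cut to enone 17, and the C7=C8 double bond is traced through silyl enol ether 16 to saturated ketone 15. Dehydrogenating the ketone toward C7–C8 is regiochemically unambiguous, since C7 is the only accessible α-methylene. The alternative, trapping an ester enolate at C9 to reach an 8-ene, would have to outrun proton transfer to the new ketone. Ketone 15 is the all-equatorial, trans-fused isomer, so its C5, C8 and C9 come from equilibration.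

**Ring B from a strained bond (15 ⇒ 13 ⇒ 12 ⇒ 11).** In the reverse sense the C6–C9 bond is re-formed, turning ring B into the bicyclo[2.2.0]hexane of silyl ether 13; the C1 oxygen is then reinstated through enol triflate 12 to ketone 11. Forward, unmasking the C6 alkoxide triggers a retro-aldol cleavage driven by the strain of both four-membered rings. The C1 carbonyl is removed before ring opening, when it is the only ketone present.

**Key disconnection (11 ⇒ 9 + 10).** The C5–C6 and C9–C10 bonds are cut, giving cyclobutene 9 and enone 10. This [2+2] pairing is preferred to polar annulations because it joins the enone β-carbon to an oxygen-bearing carbon and the α-carbon to an acceptor-bearing one, an umpolung pattern that radical recombination tolerates even between fully substituted centres. The precursors are one small chiral ring and one commercial enone. The forward reaction must be head-to-tail, anti to the C8 ester and exo.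

**The cyclobutene (9 ⇒ 8 ⇒ 7 ⇒ 6 ⇒ 5 ⇒ 3 + 4; 3 ⇒ 1 + 2).** The O–Si bond, the ketal, the ester alkyl groups and finally the two ring bonds of the cyclobutane are cut, leading to di-menthyl fumarate 3 and ketene acetal 4. Diester 3 is in turn cut at both ester C–O bonds into fumaric acid 1 and two molecules of menthol 2. The auxiliary-controlled Lewis-acid [2+2] is an established way to a single trans-cyclobutane diester. Only C1 of that ring has to survive, because C2 becomes sp2 in 9.

## Roads not taken

**Alternative 1:** Vinylcyclopropane carbonylation. The cut is at C5–C6 and C6–C7, with C6 delivered as carbon monoxide. Forward, [Rh(CO)2Cl]2 under CO would open the C5–C9 bond of vinylcyclopropane A2 and join C5 to C7 through a carbonyl, giving cis-fused keto diester A1. Merits: ring B, the C6 ketone and an 8-ene arrive in one catalytic step, no C1 oxygen has to be removed, and the two esters are differentiated. Weak points: A2 is a fully substituted cyclopropane with adjacent quaternary C9 and C10, to be made from a hindered trisubstituted cycloalkene and a doubly acceptor-substituted vinyl carbenoid, with no dependable control of C10. The metal must also choose C5–C9 over C9–C10, and A1 is cis-fused and needs the same C5 equilibration. Comparison: this road would be about three steps shorter after its key step, and that advantage is real. The chosen plan offsets it with a proven source of absolute configuration and with partners 9 and 10 reached by routine steps.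

**Alternative 2:** Hydroxyl-directed double carbonylation. The cut is at C8–C12 and C9–C11, both carboxyl carbons coming from CO. Forward, PdCl2/CuCl2/CO/MeOH would convert homoallylic alcohol A4 into bridged lactone ester A3 by syn addition across the alkene. Merits: it is the most economical way to the cis 8β,9β pattern, with no hydrogenation and no unsaturation to place. Weak points: the second insertion occurs at C9 next to the quaternary C10, and A4 needs its own enantioselective decalin synthesis. Above all, O6 ends up locked in the lactone: opening it and acylating an axial hydroxyl beside an axial carboxyl that recloses is the very problem the target poses. The C11 methyl ester would also have to be cleaved in the presence of the trienoate. Comparison: clearly better in step count and in directness for C8/C9. The chosen plan offsets this by never letting O6 and C12 meet, since O6 is acylated while C8 is still sp2.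

**Alternative 3:** Silyloxydiene intramolecular Diels–Alder. The cut is at C5–C10 and C8–C9. Forward, Cu(SbF6)2 with a tert-butyl bis(oxazoline) ligand would cyclise triene A6 to trans-fused adduct A5, closing both rings. Merits: C5, C8, C9 and C10 are set in one catalytic enantioselective step with the target's relative configuration, and the C6 oxygen is in place. Weak points: the dienophile is β,β-disubstituted and the diene terminus C5 is neopentyl, so the C5–C10 bond must form between a quaternary and a neopentyl carbon in a concerted, sterically sensitive, two-point-bound transition state. A6 needs a linear synthesis with a geometrically defined silyl enol ether. After hydrolysis the 6-ketone sits beside an axial C12 ester, so reduction leads into the same lactone as in Alternative 2. Comparison: superior in stereochemical economy if the cycloaddition proceeds. The chosen plan offsets this by making its crowded bond by diradical recombination, and by having every later centre follow a thermodynamic or steric default.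

Key step: step 7

Assumption: di-(−)-menthyl fumarate is taken to give the (1S,2R)-cyclobutane with 1,1-dimethoxyethene under a dialkylaluminium chloride, so the (1R,2S) series needed here is drawn from (+)-menthol.

Convention: drimane numbering is used (C11 on C9, C12 on C8, C15 on C10); β is the face of the C10 methyl group.

## Steps

Step 1
Reactants: 1 fumaric acid; 2 (1S,2R,5S)-(+)-menthol (two equivalents)
Product: 3 di-(+)-menthyl fumarate
Conditions: 2 (2.2 equiv), TsOH·H2O (cat.), toluene, reflux, Dean–Stark
Reagents that add atoms: (1S,2R,5S)-(+)-menthol (the second equivalent of 2), CC(C)[C@H]1CC[C@H](C)C[C@@H]1O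
Why: Twofold Fischer esterification, one molecule of 2 on each carboxyl group of 1, driven by azeotropic removal of the two equivalents of water; the E geometry is the stable one under acid, and the carbinol centre of menthol is untouched because its C–O bond is not broken.

Step 2
Reactants: 3 di-(+)-menthyl fumarate; 4 1,1-dimethoxyethene
Product: 5 di-(+)-menthyl (1R,2S)-3,3-dimethoxycyclobutane-1,2-dicarboxylate (trans)
Conditions: iBu2AlCl, toluene/hexane, −78 °C
Reagents that add atoms: none
Why: Lewis-acid-promoted stepwise [2+2] of a ketene acetal with a fumarate (conjugate addition, then ring closure of the zwitterion); the aluminium-bound menthyl esters screen one face, so both ring centres should form with high diastereocontrol and the trans relationship of the fumarate is kept.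

Step 3
Reactants: 5 di-(+)-menthyl (1R,2S)-3,3-dimethoxycyclobutane-1,2-dicarboxylate
Product: 6 (1R,2S)-3,3-dimethoxycyclobutane-1,2-dicarboxylic acid
Conditions: KOH (excess), MeOH/THF/H2O, 55 °C; then aq. HCl to pH 3, 0 °C
Reagents that add atoms: potassium hydroxide, [K+].[OH-]
Why: Saponification of the hindered esters; epimerisation at C2 is harmless because that centre becomes sp2 in step 6, and C1 is the less acidic position and becomes α to a carboxylate once its own ester is cleaved.

Step 4
Reactants: 6 (1R,2S)-3,3-dimethoxycyclobutane-1,2-dicarboxylic acid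
Product: 7 di-tert-butyl (1R,2S)-3,3-dimethoxycyclobutane-1,2-dicarboxylate
Conditions: O-tert-butyl-N,N′-diisopropylisourea (3 equiv), CH2Cl2, rt
Reagents that add atoms: O-tert-butyl-N,N′-diisopropylisourea, CC(C)NC(=NC(C)C)OC(C)(C)C
Why: tert-Butyl ester formation at both carboxyl groups through the protonated isourea under neutral conditions, which leave the ketal and both stereocentres untouched.

Step 5
Reactants: 7 di-tert-butyl (1R,2S)-3,3-dimethoxycyclobutane-1,2-dicarboxylate
Product: 8 di-tert-butyl (1R,2S)-3-oxocyclobutane-1,2-dicarboxylate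
Conditions: TsOH·H2O (cat.), acetone/H2O, rt
Reagents that add atoms: water, O
Why: Mild acetal hydrolysis; tert-butyl esters survive dilute aqueous acid at room temperature, and the β-keto ester centre C2 settles trans to C1.

Step 6
Reactants: 8 di-tert-butyl (1R,2S)-3-oxocyclobutane-1,2-dicarboxylate
Product: 9 di-tert-butyl (1R)-3-(tert-butyldimethylsilyloxy)cyclobut-2-ene-1,2-dicarboxylate
Conditions: TBSOTf, Et3N, CH2Cl2, 0 °C
Reagents that add atoms: tert-butyldimethylsilyl trifluoromethanesulfonate, CC(C)(C)[Si](C)(C)OS(=O)(=O)C(F)(F)F
Why: Soft enolisation of a β-keto ester, which occurs only toward the doubly activated C2; C1 is not deprotonated by the amine because its anion would place a second sp2 centre on the cyclobutene.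

Step 7
Reactants: 9 di-tert-butyl (1R)-3-(tert-butyldimethylsilyloxy)cyclobut-2-ene-1,2-dicarboxylate; 10 2,4,4-trimethylcyclohex-2-en-1-one
Product: 11 di-tert-butyl 6-(tert-butyldimethylsilyloxy)-1-oxo-6,9-cyclodrimane-11,12-dioate (cis-anti-cis photoadduct)
Conditions: hν (350–366 nm), degassed CH2Cl2, −20 °C, excess 10
Reagents that add atoms: none
Why: Light above 340 nm excites only enone 10 (the β-silyloxy acrylate of 9 is transparent there); after intersystem crossing the triplet enone adds to the ground-state cyclobutene through a triplet 1,4-diradical that closes after spin inversion, which is the enone–alkene [2+2] photocycloaddition of the de Mayo type, known for cyclohexenones with silyloxy- and with ester-substituted cyclobutenes. The one new ring, the cyclobutane C5–C6–C9–C10, closes by radical recombination of the 1,4-diradical and is fused to the existing four-membered ring as a bicyclo[2.2.0]hexane. The step needs the head-to-tail orientation (C5 to C6, C10 to C9), which is secured twice: the donor-bearing C6 pairs with the enone β-carbon and the acceptor-bearing C9 with the α-carbon, and either first bond leaves a stabilised radical (α-ester at C9 or α-oxy at C6). C6 and C9 are set by the face of the flat cyclobutene that is attacked, which should be the one anti to the C8 ester. C10 and C5 are set by the exo approach, with ring A turned away from the C7–C8 bridge, and by the cis fusion that a four-membered ring imposes on a six-membered one, so the C8 centre of 9 fixes C10 absolutely. Adducts that differ only at C5 are harmless because C5 is reset in step 10, whereas endo or syn-face adducts carry the wrong C10 and, being diastereomers of 11, are removed by chromatography here.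

Step 8
Reactants: 11 cis-anti-cis photoadduct
Product: 12 C1 enol triflate of 11 (1-trifluoromethanesulfonyloxy-1-ene)
Conditions: KN(SiMe3)2, THF, −78 °C; then PhNTf2, −78 → 0 °C
Reagents that add atoms: N-phenylbis(trifluoromethanesulfonimide), O=S(=O)(N(c1ccccc1)S(=O)(=O)C(F)(F)F)C(F)(F)F
Why: Enolate O-triflation; C10 is quaternary, so the only ketone enolate is the one toward C2, and the ketone is far more acidic than the ester α-hydrogen on the cyclobutane.

Step 9
Reactants: 12 C1 enol triflate
Product: 13 di-tert-butyl 6-(tert-butyldimethylsilyloxy)-6,9-cyclodrim-1-ene-11,12-dioate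
Conditions: Pd(OAc)2 (cat.), PPh3, Bu3N, HCO2H, DMF, 50 °C
Reagents that add atoms: none
Why: Palladium-catalysed formate reduction of an enol triflate (oxidative addition to zerovalent palladium, formate decarboxylation, reductive elimination); it removes the C1 oxygen without a radical or cation next to the strained ring, and the vinylpalladium species has no β-carbon elimination open to it.

Step 10
Reactants: 13 di-tert-butyl 6-(tert-butyldimethylsilyloxy)-6,9-cyclodrim-1-ene-11,12-dioate
Product: 15 di-tert-butyl 6-oxodrim-1-ene-11,12-dioate (trans-fused; 5α-H; 8α and 9β esters), via cis-fused 6-oxo diester 14 (not isolated)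
Conditions: Bu4NF, THF, 0 °C → rt; then KOtBu (cat.), tBuOH/THF, rt
Reagents that add atoms: none
Why: Fluoride frees the C6 alkoxide, and retro-aldol cleavage of the C6–C9 bond releases the strain of both four-membered rings and gives ring B with a C6 ketone. The alkoxide base then equilibrates C5 (α to the ketone) and C8 and C9 (α to the esters) to the trans-fused, all-equatorial isomer, and tert-butyl esters do not exchange under these conditions.

Step 11
Reactants: 15 di-tert-butyl 6-oxodrim-1-ene-11,12-dioate
Product: 16 di-tert-butyl 6-(trimethylsilyloxy)drima-1,6-diene-11,12-dioate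
Conditions: LiN(iPr)2, THF, −78 °C; Me3SiCl, −78 → 0 °C
Reagents that add atoms: chlorotrimethylsilane, C[Si](C)(C)Cl
Why: Kinetic enolisation of the ketone at the only accessible α-position, C7 (C5 is tertiary and flanked by two quaternary carbons; the ester α-hydrogens are far less acidic), followed by O-silylation.

Step 12
Reactants: 16 di-tert-butyl 6-(trimethylsilyloxy)drima-1,6-diene-11,12-dioate
Product: 17 di-tert-butyl 6-oxodrima-1,7-diene-11,12-dioate (9α-H)
Conditions: Pd(OAc)2 (1.1 equiv), MeCN, rt
Reagents that add atoms: none
Why: Saegusa–Ito oxidation: the divalent palladium enolate at C7 can lose a β-hydrogen only from C8, so the double bond forms at C7–C8; the medium is weakly acidic, which protects the now vinylogously acidic C9–H.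

Step 13
Reactants: 17 di-tert-butyl 6-oxodrima-1,7-diene-11,12-dioate
Product: 18 di-tert-butyl 6β-hydroxydrima-1,7-diene-11,12-dioate
Conditions: NaBH4, CeCl3·7H2O, MeOH, −40 °C
Reagents that add atoms: none
Why: Luche 1,2-reduction; hydride approaches from the α face because the β face is blocked by the axial C10 and 4β methyl groups, giving the axial 6β alcohol.

Step 14
Reactants: 18 di-tert-butyl 6β-hydroxydrima-1,7-diene-11,12-dioate; 19 2-(diethoxyphosphoryl)acetic acid
Product: 20 di-tert-butyl 6β-[2-(diethoxyphosphoryl)acetoxy]drima-1,7-diene-11,12-dioate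
Conditions: DCC, DMAP (cat.), CH2Cl2, 0 °C → rt
Reagents that add atoms: none
Why: Steglich esterification; the carbodiimide-activated phosphonoacetic acid is a small, very electrophilic acyl donor suited to a hindered axial alcohol, and C8 is still sp2, so the C12 ester cannot lactonise onto O6.

Step 15
Reactants: 20 di-tert-butyl 6β-[2-(diethoxyphosphoryl)acetoxy]drima-1,7-diene-11,12-dioate
Product: 21 di-tert-butyl 6β-[2-(diethoxyphosphoryl)acetoxy]drimane-11,12-dioate (8α-H, 9α-H)
Conditions: H2 (4 atm), 5% Rh/Al2O3, EtOAc, rt
Reagents that add atoms: none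
Why: Heterogeneous syn hydrogenation from the α face, which is opposite the axial C10 methyl and the 6β ester, puts hydrogen on C8α and so the C12 ester axial β, cis to C11; the same step saturates the 1-ene. Rhodium on alumina is chosen because it has little tendency to cleave allylic C–O bonds.

Step 16
Reactants: 21 di-tert-butyl 6β-[2-(diethoxyphosphoryl)acetoxy]drimane-11,12-dioate; 22 (2E,4E)-hexa-2,4-dienal
Product: 23 di-tert-butyl 6β-[(2E,4E,6E)-octa-2,4,6-trienoyloxy]drimane-11,12-dioate
Conditions: LiCl, DBU, MeCN, 0 °C → rt
Reagents that add atoms: none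
Why: Horner–Wadsworth–Emmons olefination with a stabilised phosphonate gives the new 2E double bond; the amidine base deprotonates only the phosphonoacetate and is too weak to epimerise the axial C8 ester.

Step 17
Reactants: 23 di-tert-butyl 6β-[(2E,4E,6E)-octa-2,4,6-trienoyloxy]drimane-11,12-dioate
Product: 24 6β-[(2E,4E,6E)-octa-2,4,6-trienoyloxy]drimane-11,12-dioic acid (target)
Conditions: CF3CO2H/CH2Cl2 (1:4), 0 °C → rt
Reagents that add atoms: none
Why: Acidolysis of tert-butyl esters by alkyl–oxygen cleavage, which is independent of the crowding at C11 and leaves the secondary trienoate, the electron-poor triene and the C8/C9 configurations untouched.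

## Compound list

1 | fumaric acid | OC(=O)/C=C/C(=O)O | starting material
2 | (1S,2R,5S)-(+)-menthol | CC(C)[C@H]1CC[C@H](C)C[C@@H]1O | starting material
3 | di-(+)-menthyl fumarate, bis[(1S,2R,5S)-2-isopropyl-5-methylcyclohexyl] (E)-but-2-enedioate | CC(C)[C@H]1CC[C@H](C)C[C@@H]1OC(=O)/C=C/C(=O)O[C@H]2C[C@@H](C)CC[C@@H]2C(C)C | intermediate
4 | 1,1-dimethoxyethene | COC(=C)OC | starting material
5 | di-(+)-menthyl (1R,2S)-3,3-dimethoxycyclobutane-1,2-dicarboxylate (trans) | CC(C)[C@H]1CC[C@H](C)C[C@@H]1OC(=O)[C@@H]2CC(OC)(OC)[C@H]2C(=O)O[C@H]3C[C@@H](C)CC[C@@H]3C(C)C | intermediate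
6 | (1R,2S)-3,3-dimethoxycyclobutane-1,2-dicarboxylic acid | OC(=O)[C@@H]1CC(OC)(OC)[C@H]1C(=O)O | intermediate
7 | di-tert-butyl (1R,2S)-3,3-dimethoxycyclobutane-1,2-dicarboxylate | CC(C)(C)OC(=O)[C@@H]1CC(OC)(OC)[C@H]1C(=O)OC(C)(C)C | intermediate
8 | di-tert-butyl (1R,2S)-3-oxocyclobutane-1,2-dicarboxylate | CC(C)(C)OC(=O)[C@@H]1CC(=O)[C@H]1C(=O)OC(C)(C)C | intermediate
9 | di-tert-butyl (1R)-3-(tert-butyldimethylsilyloxy)cyclobut-2-ene-1,2-dicarboxylate | CC(C)(C)OC(=O)C1=C(O[Si](C)(C)C(C)(C)C)C[C@H]1C(=O)OC(C)(C)C | intermediate
10 | 2,4,4-trimethylcyclohex-2-en-1-one | CC1=CC(C)(C)CCC1=O | starting material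
11 | cis-anti-cis photoadduct, di-tert-butyl 6-(tert-butyldimethylsilyloxy)-1-oxo-6,9-cyclodrimane-11,12-dioate (5β-H, C12 ester exo) | CC(C)(C)[Si](C)(C)O[C@]13C[C@@H](C(=O)OC(C)(C)C)[C@]3(C(=O)OC(C)(C)C)[C@@]2(C)C(=O)CCC(C)(C)[C@@H]12 | intermediate
12 | C1 enol triflate of 11, di-tert-butyl 6-(tert-butyldimethylsilyloxy)-1-(trifluoromethanesulfonyloxy)-6,9-cyclodrim-1-ene-11,12-dioate | CC(C)(C)[Si](C)(C)O[C@]13C[C@@H](C(=O)OC(C)(C)C)[C@]3(C(=O)OC(C)(C)C)[C@@]2(C)C(OS(=O)(=O)C(F)(F)F)=CCC(C)(C)[C@@H]12 | intermediate
13 | di-tert-butyl 6-(tert-butyldimethylsilyloxy)-6,9-cyclodrim-1-ene-11,12-dioate | CC(C)(C)[Si](C)(C)O[C@]13C[C@@H](C(=O)OC(C)(C)C)[C@]3(C(=O)OC(C)(C)C)[C@@]2(C)C=CCC(C)(C)[C@@H]12 | intermediate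
14 | cis-fused di-tert-butyl 6-oxodrim-1-ene-11,12-dioate (5β-H, 8α ester, C9 epimers) | O=C1C[C@@H](C(=O)OC(C)(C)C)C(C(=O)OC(C)(C)C)[C@@]2(C)C=CCC(C)(C)[C@@H]12 | intermediate
15 | di-tert-butyl 6-oxodrim-1-ene-11,12-dioate (trans-fused, 5α-H, 8α and 9β esters) | O=C1C[C@@H](C(=O)OC(C)(C)C)[C@H](C(=O)OC(C)(C)C)[C@@]2(C)C=CCC(C)(C)[C@H]12 | intermediate
16 | di-tert-butyl 6-(trimethylsilyloxy)drima-1,6-diene-11,12-dioate | C[Si](C)(C)OC1=C[C@@H](C(=O)OC(C)(C)C)[C@H](C(=O)OC(C)(C)C)[C@@]2(C)C=CCC(C)(C)[C@H]12 | intermediate
17 | di-tert-butyl 6-oxodrima-1,7-diene-11,12-dioate (9α-H) | O=C1C=C(C(=O)OC(C)(C)C)[C@H](C(=O)OC(C)(C)C)[C@@]2(C)C=CCC(C)(C)[C@H]12 | intermediate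
18 | di-tert-butyl 6β-hydroxydrima-1,7-diene-11,12-dioate | O[C@@H]1C=C(C(=O)OC(C)(C)C)[C@H](C(=O)OC(C)(C)C)[C@@]2(C)C=CCC(C)(C)[C@H]12 | intermediate
19 | 2-(diethoxyphosphoryl)acetic acid | CCOP(=O)(OCC)CC(=O)O | starting material
20 | di-tert-butyl 6β-[2-(diethoxyphosphoryl)acetoxy]drima-1,7-diene-11,12-dioate | CCOP(=O)(OCC)CC(=O)O[C@@H]1C=C(C(=O)OC(C)(C)C)[C@H](C(=O)OC(C)(C)C)[C@@]2(C)C=CCC(C)(C)[C@H]12 | intermediate
21 | di-tert-butyl 6β-[2-(diethoxyphosphoryl)acetoxy]drimane-11,12-dioate (8α-H, 9α-H) | CCOP(=O)(OCC)CC(=O)O[C@@H]1C[C@H](C(=O)OC(C)(C)C)[C@H](C(=O)OC(C)(C)C)[C@@]2(C)CCCC(C)(C)[C@H]12 | intermediate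
22 | (2E,4E)-hexa-2,4-dienal | C/C=C/C=C/C=O | starting material
23 | di-tert-butyl 6β-[(2E,4E,6E)-octa-2,4,6-trienoyloxy]drimane-11,12-dioate | C/C=C/C=C/C=C/C(=O)O[C@@H]1C[C@H](C(=O)OC(C)(C)C)[C@H](C(=O)OC(C)(C)C)[C@@]2(C)CCCC(C)(C)[C@H]12 | intermediate
24 | 6β-[(2E,4E,6E)-octa-2,4,6-trienoyloxy]drimane-11,12-dioic acid (5α-H, 8α-H, 9α-H, 10β-methyl) | C/C=C/C=C/C=C/C(=O)O[C@@H]1C[C@H](C(=O)O)[C@H](C(=O)O)[C@@]2(C)CCCC(C)(C)[C@H]12 | target

## Step count and least certain steps

Total: 17 steps. Longest linear sequence: 17 steps, from fumaric acid 1 to 24; compounds 2, 4, 10, 19 and 22 enter along the way.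

**Step 7 (key step).** The alkene of 9 is fully substituted and has to bond to a quaternary-to-be carbon, so addition may be slow and the exo preference may erode or invert. The main adduct would then carry ring A on the concave face and thereby the wrong C10. Fallback: since C8 is erased at 15, only C10 matters, and the mirror-image cyclobutene can be used with the endo mode.
- Fumaric acid 1 is esterified with two equivalents of natural (−)-menthol to di-(−)-menthyl fumarate F1.
- F1 and 4 give ketal diester F2, then diacid F3, di-tert-butyl ketal F4, ketone F5 and silyl enol ether F6, all under the conditions of steps 2 to 6.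
- Irradiation of F6 with 10 and isolation of the cis-syn-cis adduct F7, which has the required C10, is followed by triflation to F8 and reduction to alkene F9.
- The conditions of step 10 open F9 to cis-fused ketone F10 and equilibrate it, returning the route at 15.

**Step 3.** The forcing base needed for the hindered menthyl esters may partly epimerise C1, which would lower the enantiomeric purity of everything downstream. The ketal may also be lost on acidification, followed by decarboxylation. Fallback: reductive removal of the auxiliary. LiAlH4 reduces 5 to the trans diol F11 with release of menthol, and oxidation of both primary alcohols (TEMPO cat., NaOCl cat., NaClO2, phosphate buffer, MeCN) returns diacid 6.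

**Step 10.** The C5 equilibrium may not lie far enough on the trans side, because the adjacent gem-dimethyl group and the ring A double bond both perturb the usual preference; equilibration at the hindered C9 may also be incomplete. Fallback: kinetic instead of thermodynamic control at C5. The mixture of 14 and 15 is converted into the more substituted silyl enol ether F12 (Me3SiCl, NaI, Et3N, MeCN). Protonation at −78 °C (Bu4NF/AcOH) should occur from the α face, since the β face is screened by the C10 and 4β methyl groups, and gives 15.

**Step 12.** In 17 the C9 hydrogen is α to an ester and γ to the enone, and allylic strain with the C8 ester may favour the wrong C9 epimer, so C9 may epimerise here or in step 13. Fallback: take the C9 centre out of the problem.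
- 17, as any C9 mixture, is deprotonated (KOtBu, THF, −78 °C) and the dienolate is quenched kinetically at C7 with AcOH to give the deconjugated 8-ene F13.
- NaBH4/CeCl3·7H2O gives alcohol F14, and acylation with 19 gives phosphonoacetate F15.
- Hydrogenation of the tetrasubstituted alkene from the α face (H2 at higher pressure, Rh/Al2O3) sets C8 and C9 together and returns the route at 21.

**Step 15.** The allylic C6–O bond may undergo hydrogenolysis, or face selectivity at C8 may be incomplete. Fallback: hydrogenate before C6 becomes an allylic ester. Enone 17 is hydrogenated (H2, Pd/C, EtOAc) from the α face to saturated ketone F16. NaBH4 then gives axial alcohol F17, which is acylated at once with 19 under the conditions of step 14 to reach 21 before it can lactonise onto the axial C12 ester.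

## Further compounds

F1 | step 7 | di-(−)-menthyl fumarate, bis[(1R,2S,5R)-2-isopropyl-5-methylcyclohexyl] (E)-but-2-enedioate | CC(C)[C@@H]1CC[C@@H](C)C[C@H]1OC(=O)/C=C/C(=O)O[C@@H]2C[C@H](C)CC[C@H]2C(C)C
F2 | step 7 | di-(−)-menthyl (1S,2R)-3,3-dimethoxycyclobutane-1,2-dicarboxylate | CC(C)[C@@H]1CC[C@@H](C)C[C@H]1OC(=O)[C@H]2CC(OC)(OC)[C@@H]2C(=O)O[C@@H]3C[C@H](C)CC[C@H]3C(C)C
F3 | step 7 | (1S,2R)-3,3-dimethoxycyclobutane-1,2-dicarboxylic acid | OC(=O)[C@H]1CC(OC)(OC)[C@@H]1C(=O)O
F4 | step 7 | di-tert-butyl (1S,2R)-3,3-dimethoxycyclobutane-1,2-dicarboxylate | CC(C)(C)OC(=O)[C@H]1CC(OC)(OC)[C@@H]1C(=O)OC(C)(C)C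
F5 | step 7 | di-tert-butyl (1S,2R)-3-oxocyclobutane-1,2-dicarboxylate | CC(C)(C)OC(=O)[C@H]1CC(=O)[C@@H]1C(=O)OC(C)(C)C
F6 | step 7 | di-tert-butyl (1S)-3-(tert-butyldimethylsilyloxy)cyclobut-2-ene-1,2-dicarboxylate | CC(C)(C)OC(=O)C1=C(O[Si](C)(C)C(C)(C)C)C[C@@H]1C(=O)OC(C)(C)C
F7 | step 7 | cis-syn-cis photoadduct of F6 and 10, di-tert-butyl 6-(tert-butyldimethylsilyloxy)-1-oxo-6,9-cyclodrimane-11,12-dioate (C6, C8, C9 epimer of 11) | CC(C)(C)[Si](C)(C)O[C@@]13C[C@H](C(=O)OC(C)(C)C)[C@@]3(C(=O)OC(C)(C)C)[C@@]2(C)C(=O)CCC(C)(C)[C@@H]12
F8 | step 7 | C1 enol triflate of F7 | CC(C)(C)[Si](C)(C)O[C@@]13C[C@H](C(=O)OC(C)(C)C)[C@@]3(C(=O)OC(C)(C)C)[C@@]2(C)C(OS(=O)(=O)C(F)(F)F)=CCC(C)(C)[C@@H]12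
F9 | step 7 | 1-ene from F8 (C6, C8, C9 epimer of 13) | CC(C)(C)[Si](C)(C)O[C@@]13C[C@H](C(=O)OC(C)(C)C)[C@@]3(C(=O)OC(C)(C)C)[C@@]2(C)C=CCC(C)(C)[C@@H]12
F10 | step 7 | cis-fused di-tert-butyl 6-oxodrim-1-ene-11,12-dioate (5β-H, 8β ester, C9 epimers) | O=C1C[C@H](C(=O)OC(C)(C)C)C(C(=O)OC(C)(C)C)[C@@]2(C)C=CCC(C)(C)[C@@H]12
F11 | step 3 | [(1R,2R)-3,3-dimethoxycyclobutane-1,2-diyl]dimethanol (trans) | OC[C@@H]1CC(OC)(OC)[C@H]1CO
F12 | step 10 | di-tert-butyl 6-(trimethylsilyloxy)drima-1,5-diene-11,12-dioate | C[Si](C)(C)OC=1C[C@@H](C(=O)OC(C)(C)C)[C@H](C(=O)OC(C)(C)C)[C@@]2(C)C=CCC(C)(C)C2=1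
F13 | step 12 | di-tert-butyl 6-oxodrima-1,8-diene-11,12-dioate | O=C1CC(C(=O)OC(C)(C)C)=C(C(=O)OC(C)(C)C)[C@@]2(C)C=CCC(C)(C)[C@H]12
F14 | step 12 | di-tert-butyl 6β-hydroxydrima-1,8-diene-11,12-dioate | O[C@@H]1CC(C(=O)OC(C)(C)C)=C(C(=O)OC(C)(C)C)[C@@]2(C)C=CCC(C)(C)[C@H]12
F15 | step 12 | di-tert-butyl 6β-[2-(diethoxyphosphoryl)acetoxy]drima-1,8-diene-11,12-dioate | CCOP(=O)(OCC)CC(=O)O[C@@H]1CC(C(=O)OC(C)(C)C)=C(C(=O)OC(C)(C)C)[C@@]2(C)C=CCC(C)(C)[C@H]12
F16 | step 15 | di-tert-butyl 6-oxodrimane-11,12-dioate (8α-H, 9α-H) | O=C1C[C@H](C(=O)OC(C)(C)C)[C@H](C(=O)OC(C)(C)C)[C@@]2(C)CCCC(C)(C)[C@H]12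
F17 | step 15 | di-tert-butyl 6β-hydroxydrimane-11,12-dioate (8α-H, 9α-H) | O[C@@H]1C[C@H](C(=O)OC(C)(C)C)[C@H](C(=O)OC(C)(C)C)[C@@]2(C)CCCC(C)(C)[C@H]12
A1 | alternative 1 | 11-ethyl 12-methyl 6-oxo-5-epi-drim-8-ene-11,12-dioate (cis-fused) | O=C1CC(C(=O)OC)=C(C(=O)OCC)[C@@]2(C)CCCC(C)(C)[C@@H]12
A2 | alternative 1 | ethyl 7-[1-(methoxycarbonyl)ethenyl]-1,5,5-trimethylbicyclo[4.1.0]heptane-7-carboxylate (vinylcyclopropane, vinyl group exo) | C=C(C(=O)OC)[C@]1(C(=O)OCC)[C@@]2(C)CCCC(C)(C)[C@@H]12
A3 | alternative 2 | methyl 6β,12-epoxy-12-oxodrimane-11-oate (bridged 6β,12-lactone 11-methyl ester) | O=C1O[C@@H]2C[C@H]1[C@H](C(=O)OC)[C@@]3(C)CCCC(C)(C)[C@H]23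
A4 | alternative 2 | 11,12-dinordrim-8-en-6β-ol | O[C@@H]1CC=C[C@@]2(C)CCCC(C)(C)[C@H]12
A5 | alternative 3 | trans-fused cycloadduct, methyl 6-(tert-butyldimethylsilyloxy)-11-oxo-11-(2-oxo-1,3-oxazolidin-3-yl)drim-6-en-12-oate | CC(C)(C)[Si](C)(C)OC1=C[C@H](C(=O)OC)[C@H](C(=O)N3CCOC3=O)[C@@]2(C)CCCC(C)(C)[C@H]12
A6 | alternative 3 | methyl (2E,4Z,10E)-4-(tert-butyldimethylsilyloxy)-6,6,10-trimethyl-12-oxo-12-(2-oxo-1,3-oxazolidin-3-yl)dodeca-2,4,10-trienoate | COC(=O)/C=C/C(O[Si](C)(C)C(C)(C)C)=C/C(C)(C)CCC/C(C)=C/C(=O)N1CCOC1=O
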